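## The problem

The target is an achiral diaryl ether in which two benzoic acids are joined through an oxygen that lies ortho to the carboxyl group on each ring. The central C–O bond therefore links two hindered positions: C2 of ring A, between the C1 carboxyl and the C3 hydroxyl, and C2' of ring B, beside the C1' carboxyl. Ring B (C1' CO2H, C2' O, C4' CH3, C6' OH) has a simple 1,2,3,5-pattern that can be bought almost complete. Ring A is the hard part: five different substituents in a fixed order (C1 CO2H, C2 OAr, C3 OH, C4 Cl, C5 OCH3) and a single hydrogen at C6. Chlorine is locked between two oxygens, and the three oxygens must end as aryl ether, free phenol and methyl ether, which electrophilic substitution on a preformed arene cannot be trusted to deliver. There is no stereocentre, so every control problem is one of regiochemistry and of telling like groups apart. Three features will not survive rough treatment: the ring B acid (a 2,6-dioxygenated benzoic acid, which decarboxylates in hot acid), the aryl chloride (which rules out hydrogenolysis) and the free phenols (which make both rings easy to oxidise or chlorinate). What opens a short route is that the oxygens on C2 and C5 of ring A are para, with the C3 oxygen and the C4 chlorine on the carbons between them. This is the pattern of a mono-protected hydroquinone that unfolds from a 4-alkenyl-4-oxycyclobutenone, with C5, C4, C3 and C2 coming from squaric acid and C1 and C6 from an alkene.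

## Retrosynthesis

**20 ⇒ 19.** The two O–CH(CH3)2 bonds, at C3 of ring A and C6' of ring B, are cut last. Isopropyl is preferred to benzyl, whose hydrogenolysis would endanger the C4–Cl bond, and to methyl, which would have to be told apart from the C5 methyl ether. Diacid 19 differs from 20 only by these two alkyl groups but has no free phenol, so it can be oxidised and handled safely. The forward step asks a boron trihalide to cleave two secondary alkyl aryl ethers and leave the unchelated methyl ether, the diaryl ether and the chloride.

**19 ⇒ 18.** No skeletal bond is cut; both carboxyl carbons go back to the aldehyde level. Carrying them as esters was rejected because the ring B ester would be doubly ortho-substituted and its saponification slow, next to an acid that decarboxylates easily. As formyl groups they also serve the next disconnection as activating groups. The forward step is a single chlorite oxidation of two non-enolisable aryl aldehydes in dialdehyde 18.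

**18 ⇒ 13 + 17.** The bond between the ether oxygen and C2' of ring B is cut. Cutting on the other side would need a halogen on C2 of ring A, whereas the key step delivers an oxygen there, so ring A has to be the nucleophile. Addition–elimination on the ortho-fluorobenzaldehyde 17 is preferred to a palladium-catalysed coupling of a ring B triflate for two reasons. The ring A chloride is never exposed to an oxidative-addition catalyst, and a phenol beside a formyl group, less suited to catalysed C–O couplings, is an accepted nucleophile for this substitution. The cut divides the molecule into two benzaldehydes of similar size. The forward reaction must displace the fluoride ortho to the ring B formyl group and not the ring A chloride para to the other formyl group.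

**17 ⇒ 15 ⇒ 14.** The C1'–CHO bond is cut, then the O–isopropyl bond. The hydrogen between fluorine and the alkoxy group of 15 is the most acidic on the ring, so directed lithiation and formylation place the formyl carbon exactly where C1' must be. This is shorter than degrading a benzoic acid to a fluoroarene. Phenol 14 already carries the 1,3,5-pattern of fluorine, oxygen and methyl.

**13 ⇒ 12 ⇒ 11 ⇒ 10.** Only heteroatom bonds change: the C5 O–CH3 bond, the O–Si bond on the C2 oxygen and the two C–OEt bonds of the acetal. Phenol 10 carries the para oxygens already distinguished, as free OH on C5 and silyl ether on C2. Methylation to 11 and fluoride followed by acid (through 12) give salicylaldehyde 13 without any selective alkylation of a hydroquinone. The acetal is kept until the silyl ether is gone so that nothing oxidisable is carried through the thermolysis.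

**10 ⇒ 7 (key disconnection).** The C5–C6 bond of ring A is cut and C5 is reconnected to C2, which folds the benzene ring back into cyclobutenone 7. Against the neighbouring idea of building ring A by stepwise substitution, this cut fixes all five substituents by connectivity. The ketene carbon becomes C5, the chloro and isopropoxy alkene carbons become C4 and C3, the carbinol carbon becomes C2, and the two alkene carbons become C1 and C6. The precursor has a four-membered ring, one stereocentre that does not matter and no regiochemical ambiguity. The forward reaction is asked for outward rotation of the silyloxy group in the ring opening and for closure of the ketene onto a 1,1-disubstituted alkene.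

**7 ⇒ 3 + 4 (through 5 and 6).** The bond between the carbinol carbon and the alkenyl carbon is cut, giving chloro isopropyl squarate 3 and the alkenyllithium 5 from bromoacetal 4. The alternative of introducing chlorine after the addition costs steps and is held in reserve. The forward step needs 1,2-addition at the carbonyl beside the isopropoxy carbon (the one that is not a vinylogous ester) and capture of alkoxide 6 by a silyl triflate.

**3 ⇒ 2 ⇒ 1.** The C–O(isopropyl) bond and the two C–Cl bonds are cut, which leads through squaryl dichloride 2 to squaric acid 1. The first substitution deactivates the second, so one equivalent of the alcohol should stop at the mono-ester.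

## Roads not taken

**Alternative 1:** ring B from a 2-pyrone. The cut is made in ring B, at C4'–C5' and C6'–C1'. The 4-aryloxy-2-pyrone A1 (methyl 4-[2-(benzyloxy)-3-chloro-4-methoxy-6-(methoxycarbonyl)phenoxy]-6-methyl-2-oxo-2H-pyran-3-carboxylate) would react with a ketene acetal in an inverse-demand Diels–Alder reaction. Decarboxylation and loss of an alcohol would then give the diaryl ether diester A2.

- Merits: the substitution pattern of ring B follows from the polarisation of the pyrone. The aryl–oxygen bond is made on a pyrone carbon by addition–elimination, which is easier than substitution on a benzene ring and avoids heating two aldehydes with base as in step 9. In that respect it is the better road.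
- Weak points: the aryloxy group donates into the pyrone and the methyl group sits on the carbon that the nucleophilic end of the ketene acetal must attack, so the cycloaddition is slowed twice. A2 carries the ring B phenol as a methyl ether that must be distinguished from the C5 methyl ether, and a doubly ortho-substituted methyl ester that must be saponified. Its benzyl ether cannot be removed by hydrogenolysis beside the chloride.
- Comparison: this road spends its key step on the easy ring and leaves the pentasubstituted ring A to conventional arene chemistry. The chosen plan sets against it a ring A whose five substituents are fixed by construction and a deprotection that ends in one dealkylation.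

**Alternative 2:** aryne, phenoxide and carboxylation in one flask. Two bonds of ring B are cut at once, O–C2' and C1'–CO2H. Fluoride would release 3-benzyloxy-5-methylbenzyne from the silyl triflate A3 (2-(benzyloxy)-4-methyl-6-(trimethylsilyl)phenyl trifluoromethanesulfonate). The phenoxide of A4 (2-(benzyloxy)-3-chloro-6-(dimethoxymethyl)-4-methoxyphenol) would add at the aryne carbon remote from the benzyloxy group, and the aryl anion would be carboxylated to give acid A5.

- Merits: it is the most convergent of the four plans. It needs no transition metal, forms the hindered ether and the ring B carboxyl together, and needs no later oxidation of ring B. If it worked it would save about two steps over steps 7 to 10.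
- Weak points: it is a three-component reaction. The aryl anion must find the carboxylating gas before any proton source, and the same gas reversibly ties up the phenoxide as a carbonate. The nucleophile is hindered on both sides, A3 itself takes several steps, and the benzyl groups again need a non-reductive removal.
- Comparison: it does not address ring A at all. A4 is a close relative of 12 and would still have to come from the cyclobutenone chemistry. The chosen plan sets a two-component substitution of a well-documented type against the shorter but less predictable three-component step.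

**Alternative 3:** ring B by closure of a trienolate. The C5'–C6' bond of ring B is cut. A strong alkoxide base would deprotonate an isopropylidene methyl group of the dienyl malonate A6 (dimethyl 2-{1-[2-(benzyloxy)-3-chloro-4-methoxy-6-(methoxycarbonyl)phenoxy]-3-methylbut-2-en-1-ylidene}propanedioate). The trienolate would close onto one ester carbon, expel methoxide and enolise to salicylate A7.

- Merits: the ring B phenol appears free and in the right place, the regiochemistry is unambiguous and the reagents are cheap. On protecting-group economy for ring B it is better than the chosen plan, which carries an isopropyl ether there.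
- Weak points: A6 is a vinylogous carbonate, so the alkoxide base or the methoxide released can add at the aryloxy-bearing carbon and expel the ring A phenoxide, undoing the ether. Only the methyl group that can reach the ester in an s-cis trienolate closes. The ring A ester is exposed to the base. A7 still holds a doubly ortho-substituted methyl ester, to be hydrolysed beside an acid that loses carbon dioxide easily.
- Comparison: like the first alternative, it builds the ring that can be bought. The chosen plan sets against it the construction of ring A and an end game with no ester to saponify.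

Key step: step 4

Assumption: the target is achiral and 7 is used as the racemate; squaric acid, 2-bromo-3,3-diethoxyprop-1-ene and 3-fluoro-5-methylphenol are taken as purchasable.

## Route

Step 1
Reactants: 1 squaric acid
Product: 2 3,4-dichlorocyclobut-3-ene-1,2-dione (squaryl dichloride)
Conditions: (COCl)2 (2.2 equiv), DMF (cat.), CH2Cl2, rt → 40 °C; sublimation
Reagents that add atoms: oxalyl chloride, O=C(Cl)C(=O)Cl
Why: Vilsmeier-type activation (chloroiminium from DMF and oxalyl chloride) turns both vinylogous acid hydroxyls into vinylogous acid chlorides; this is the standard preparation of squaryl dichloride and the by-products are gases.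

Step 2
Reactants: 2 3,4-dichlorocyclobut-3-ene-1,2-dione
Product: 3 3-chloro-4-(propan-2-yloxy)cyclobut-3-ene-1,2-dione
Conditions: i-PrOH (1.0 equiv), CH2Cl2, 0 °C → rt, N2 sweep
Reagents that add atoms: propan-2-ol, CC(C)O
Why: Addition–elimination at a vinylogous acid chloride; once the first chloride is replaced the isopropoxy group donates into the dione and makes 3 much less electrophilic than 2, so one equivalent of alcohol should stop at the ester chloride of squaric acid.

Step 3
Reactants: 4 2-bromo-3,3-diethoxyprop-1-ene, 3 3-chloro-4-(propan-2-yloxy)cyclobut-3-ene-1,2-dione
Product: 7 rac-4-[(tert-butyldimethylsilyl)oxy]-2-chloro-4-(3,3-diethoxyprop-1-en-2-yl)-3-(propan-2-yloxy)cyclobut-2-en-1-one, via alkenyllithium 5 (not isolated), via lithium alkoxide 6 (not isolated)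
Conditions: 4, n-BuLi, THF, −78 °C; cannulate into 3, THF, −78 °C; TBSOTf, −78 → −40 °C; Et3N, aq. NaHCO3
Reagents that add atoms: tert-butyldimethylsilyl trifluoromethanesulfonate, CC(C)(C)[Si](C)(C)OS(=O)(=O)C(F)(F)F
Why: Bromine–lithium exchange gives the α-lithiated acrolein acetal 5, a known acrolein α-anion equivalent; organolithiums add 1,2 to unsymmetrical cyclobutenediones at the carbonyl that is not deactivated as a vinylogous ester, here the one beside the isopropoxy carbon, which puts Cl on C2 and the isopropoxy group on C3 of the cyclobutenone; alkoxide 6 is silylated in the flask, so the acid-labile carbinol is never isolated and no pyridine base is brought near the acetal; the new quaternary carbon forms as a racemate and is erased in step 4.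

Step 4
Reactants: 7 rac-4-[(tert-butyldimethylsilyl)oxy]-2-chloro-4-(3,3-diethoxyprop-1-en-2-yl)-3-(propan-2-yloxy)cyclobut-2-en-1-one
Product: 10 4-[(tert-butyldimethylsilyl)oxy]-2-chloro-5-(diethoxymethyl)-3-(propan-2-yloxy)phenol, via dienylketene 8 (not isolated), via cyclohexadienone 9 (not isolated)
Conditions: PhMe (degassed, 0.02 M), 110 °C, Ar
Reagents that add atoms: none
Why: This is the thermal ring expansion of a 4-alkenyl-4-oxycyclobutenone to a mono-protected hydroquinone (Moore rearrangement), the closest known reaction type being the same expansion of 4-alkenyl-4-silyloxy and 4-alkoxy cyclobutenones from squarate esters. Conrotatory 4π opening breaks the bond between the carbonyl carbon and the carbinol carbon; the silyloxy donor rotates outward, so the alkenyl group turns inward and the (3Z)-dienylketene 8 results. The ketene carbon and the terminal CH2 then close by a thermal disrotatory 6π-electrocyclisation, which forms the C5–C6 bond and the six-membered carbocycle as cyclohexa-2,4-dienone 9. Enolisation of 9 gives phenol 10, and aromatisation makes the sequence irreversible. No stereocentre is created and the one in 7 disappears. The selectivity needed is the torquoselectivity of the opening, which the oxygen substituent on the carbinol carbon secures. The regiochemistry is fixed by the connectivity of 7: ketene carbon to C5 (free OH), chloro and isopropoxy carbons to C4 and C3, carbinol carbon to C2 (silyl ether), alkene carbons to C1 (acetal) and C6 (H). High dilution and exclusion of air should keep the chloroketene from intermolecular capture and the product from oxidation, and the acetal and silyl ether are inert to neutral thermolysis.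

Step 5
Reactants: 10 4-[(tert-butyldimethylsilyl)oxy]-2-chloro-5-(diethoxymethyl)-3-(propan-2-yloxy)phenol
Product: 11 tert-butyl[3-chloro-6-(diethoxymethyl)-4-methoxy-2-(propan-2-yloxy)phenoxy]dimethylsilane
Conditions: MeI, K2CO3, acetone, rt
Reagents that add atoms: iodomethane, CI
Why: Williamson O-methylation of the only free phenol, which the ortho chlorine makes more acidic; the doubly ortho-substituted aryl silyl ether is hindered enough to stay under anhydrous carbonate at room temperature, so the para oxygens remain distinguished.

Step 6
Reactants: 11 tert-butyl[3-chloro-6-(diethoxymethyl)-4-methoxy-2-(propan-2-yloxy)phenoxy]dimethylsilane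
Product: 13 4-chloro-2-hydroxy-5-methoxy-3-(propan-2-yloxy)benzaldehyde, via phenol acetal 12 (not isolated)
Conditions: Bu4NF, THF, 0 °C; then 1 M HCl, rt
Reagents that add atoms: water, O
Why: Fluoride cleaves the aryl silyl ether, and on acidification the ortho-hydroxyaryl acetal 12 hydrolyses quickly because the electron-rich ring assists ionisation; the hydrogen-bonded salicylaldehyde 13 is stable to handling, whereas 12 is not worth isolating.

Step 7
Reactants: 14 3-fluoro-5-methylphenol
Product: 15 1-fluoro-3-methyl-5-(propan-2-yloxy)benzene
Conditions: 2-bromopropane, K2CO3, DMF, 60 °C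
Reagents that add atoms: 2-bromopropane, CC(C)Br
Why: Williamson etherification of a phenoxide with a secondary bromide in a dipolar aprotic solvent, the usual way to make aryl isopropyl ethers.

Step 8
Reactants: 15 1-fluoro-3-methyl-5-(propan-2-yloxy)benzene
Product: 17 2-fluoro-4-methyl-6-(propan-2-yloxy)benzaldehyde, via aryllithium 16 (not isolated)
Conditions: n-BuLi, THF, −78 °C; DMF, −78 → 0 °C; H2O
Reagents that add atoms: N,N-dimethylformamide, CN(C)C=O
Why: Directed ortho-metalation: the hydrogen between fluorine and the alkoxy group has two inductively withdrawing, coordinating neighbours and is removed first, as in 3-fluoroanisole; at −78 °C the ortho-fluoroaryllithium 16 should not lose fluoride to an aryne, and formylation with DMF gives 17 on aqueous work-up.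

Step 9
Reactants: 13 4-chloro-2-hydroxy-5-methoxy-3-(propan-2-yloxy)benzaldehyde, 17 2-fluoro-4-methyl-6-(propan-2-yloxy)benzaldehyde
Product: 18 4-chloro-2-[2-formyl-5-methyl-3-(propan-2-yloxy)phenoxy]-5-methoxy-3-(propan-2-yloxy)benzaldehyde
Conditions: Cs2CO3, DMSO, 100 °C
Reagents that add atoms: none
Why: Nucleophilic aromatic substitution by addition–elimination: the formyl group ortho to fluorine stabilises the anionic intermediate and fluoride is the best leaving group for this mechanism, and diaryl ethers from salicylaldehydes and 2-fluorobenzaldehydes under carbonate are well known; the ring A chloride, though para to a formyl group, sits between two alkoxy groups on an electron-rich ring and is a far poorer leaving group, and neither aldehyde can enolise.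

Step 10
Reactants: 18 4-chloro-2-[2-formyl-5-methyl-3-(propan-2-yloxy)phenoxy]-5-methoxy-3-(propan-2-yloxy)benzaldehyde
Product: 19 2-[2-carboxy-5-methyl-3-(propan-2-yloxy)phenoxy]-4-chloro-5-methoxy-3-(propan-2-yloxy)benzoic acid
Conditions: NaClO2, NaH2PO4, 2-methyl-2-butene, t-BuOH/THF/H2O, 0 °C → rt
Reagents that add atoms: NaClO2 (sodium chlorite), [Na+].[O-]Cl=O
Why: Pinnick oxidation converts both aryl aldehydes into acids under buffered, mildly acidic conditions; the alkene scavenger removes the hypochlorous acid that would otherwise chlorinate the alkoxy-substituted rings, and aryl ethers and the aryl chloride are untouched.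

Step 11
Reactants: 19 2-[2-carboxy-5-methyl-3-(propan-2-yloxy)phenoxy]-4-chloro-5-methoxy-3-(propan-2-yloxy)benzoic acid
Product: 20 2-(2-carboxy-3-hydroxy-5-methylphenoxy)-4-chloro-3-hydroxy-5-methoxybenzoic acid (the target)
Conditions: BCl3 (excess), CH2Cl2, −78 → 0 °C; then H2O, 0 °C
Reagents that add atoms: none
Why: Lewis-acid dealkylation: BCl3 cleaves aryl isopropyl ethers at low temperature by loss of the secondary alkyl group as its chloride, far faster than an unchelated aryl methyl ether, so the C5 methyl ether, the diaryl ether and the aryl chloride should remain; cold aqueous work-up hydrolyses the boron esters without heating the decarboxylation-prone ring B acid.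

## Compound list

1 | squaric acid (3,4-dihydroxycyclobut-3-ene-1,2-dione) | OC1=C(O)C(=O)C1=O | starting material
2 | 3,4-dichlorocyclobut-3-ene-1,2-dione | ClC1=C(Cl)C(=O)C1=O | intermediate
3 | 3-chloro-4-(propan-2-yloxy)cyclobut-3-ene-1,2-dione | CC(C)OC1=C(Cl)C(=O)C1=O | intermediate
4 | 2-bromo-3,3-diethoxyprop-1-ene | C=C(Br)C(OCC)OCC | starting material
5 | (3,3-diethoxyprop-1-en-2-yl)lithium (formed in the flask) | [Li]C(=C)C(OCC)OCC | intermediate
6 | lithium 3-chloro-1-(3,3-diethoxyprop-1-en-2-yl)-4-oxo-2-(propan-2-yloxy)cyclobut-2-en-1-olate, racemic (formed in the flask) | [Li]OC1(C(=C)C(OCC)OCC)C(OC(C)C)=C(Cl)C1=O | intermediate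
7 | rac-4-[(tert-butyldimethylsilyl)oxy]-2-chloro-4-(3,3-diethoxyprop-1-en-2-yl)-3-(propan-2-yloxy)cyclobut-2-en-1-one | O=C1C(Cl)=C(OC(C)C)C1(O[Si](C)(C)C(C)(C)C)C(=C)C(OCC)OCC | intermediate
8 | (3Z)-4-[(tert-butyldimethylsilyl)oxy]-2-chloro-5-(diethoxymethyl)-3-(propan-2-yloxy)hexa-1,3,5-trien-1-one (formed in the flask) | O=C=C(Cl)/C(OC(C)C)=C(\C(=C)C(OCC)OCC)O[Si](C)(C)C(C)(C)C | intermediate
9 | 4-[(tert-butyldimethylsilyl)oxy]-2-chloro-5-(diethoxymethyl)-3-(propan-2-yloxy)cyclohexa-2,4-dien-1-one (formed in the flask) | O=C1CC(C(OCC)OCC)=C(O[Si](C)(C)C(C)(C)C)C(OC(C)C)=C1Cl | intermediate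
10 | 4-[(tert-butyldimethylsilyl)oxy]-2-chloro-5-(diethoxymethyl)-3-(propan-2-yloxy)phenol | Oc1cc(C(OCC)OCC)c(O[Si](C)(C)C(C)(C)C)c(OC(C)C)c1Cl | intermediate
11 | tert-butyl[3-chloro-6-(diethoxymethyl)-4-methoxy-2-(propan-2-yloxy)phenoxy]dimethylsilane | COc1cc(C(OCC)OCC)c(O[Si](C)(C)C(C)(C)C)c(OC(C)C)c1Cl | intermediate
12 | 3-chloro-6-(diethoxymethyl)-4-methoxy-2-(propan-2-yloxy)phenol (formed in the flask) | COc1cc(C(OCC)OCC)c(O)c(OC(C)C)c1Cl | intermediate
13 | 4-chloro-2-hydroxy-5-methoxy-3-(propan-2-yloxy)benzaldehyde | COc1cc(C=O)c(O)c(OC(C)C)c1Cl | intermediate
14 | 3-fluoro-5-methylphenol | Cc1cc(O)cc(F)c1 | starting material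
15 | 1-fluoro-3-methyl-5-(propan-2-yloxy)benzene | Cc1cc(F)cc(OC(C)C)c1 | intermediate
16 | [2-fluoro-4-methyl-6-(propan-2-yloxy)phenyl]lithium (formed in the flask) | [Li]c1c(F)cc(C)cc1OC(C)C | intermediate
17 | 2-fluoro-4-methyl-6-(propan-2-yloxy)benzaldehyde | Cc1cc(F)c(C=O)c(OC(C)C)c1 | intermediate
18 | 4-chloro-2-[2-formyl-5-methyl-3-(propan-2-yloxy)phenoxy]-5-methoxy-3-(propan-2-yloxy)benzaldehyde | COc1cc(C=O)c(Oc2cc(C)cc(OC(C)C)c2C=O)c(OC(C)C)c1Cl | intermediate
19 | 2-[2-carboxy-5-methyl-3-(propan-2-yloxy)phenoxy]-4-chloro-5-methoxy-3-(propan-2-yloxy)benzoic acid | COc1cc(C(=O)O)c(Oc2cc(C)cc(OC(C)C)c2C(=O)O)c(OC(C)C)c1Cl | intermediate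
20 | 2-(2-carboxy-3-hydroxy-5-methylphenoxy)-4-chloro-3-hydroxy-5-methoxybenzoic acid | COc1cc(C(=O)O)c(Oc2cc(C)cc(O)c2C(=O)O)c(O)c1Cl | target

## Step count and least certain steps

Total: 11 steps. Longest linear sequence: 9 steps (steps 1 to 6, then 9 to 11); ring B is made in steps 7 and 8 and joins at step 9.

**Step 3 (addition to the chloro squarate).** The organolithium may attack the chlorine-bearing carbon by conjugate addition and loss of chloride in place of the carbonyl, or add a second time; the silyl triflate may also activate the acetal. The fallback brings chlorine in after the addition. It sets out from 1 and comes back at 7. Squaric acid 1 is esterified (propan-2-ol, toluene, azeotropic removal of water) to 3,4-bis(propan-2-yloxy)cyclobut-3-ene-1,2-dione F1. One carbonyl is reduced with LiAlH(Ot-Bu)3 to 4-hydroxy-2,3-bis(propan-2-yloxy)cyclobut-2-en-1-one F2, which aqueous acid converts into 3-(propan-2-yloxy)cyclobut-3-ene-1,2-dione F3. Reagent 5 adds to the carbonyl beside the isopropoxy carbon to give lithium 1-(3,3-diethoxyprop-1-en-2-yl)-4-oxo-2-(propan-2-yloxy)cyclobut-2-en-1-olate F4, which is silylated in the flask to rac-4-[(tert-butyldimethylsilyl)oxy]-4-(3,3-diethoxyprop-1-en-2-yl)-3-(propan-2-yloxy)cyclobut-2-en-1-one F5. N-Chlorosuccinimide then chlorinates the nucleophilic α-carbon of the β-alkoxy enone to give 7.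

**Step 4 (key step).** The silyl group may be transferred or lost at the temperature of ring opening and the electron-rich product oxidised by air to the quinone, which would erase the distinction between the para oxygens. The chloroketene may also be captured intermolecularly if closure onto the 1,1-disubstituted alkene is slow. The fallback gives up the silyl differentiation. It sets out from 6 and comes back at 12. Alkoxide 6 is protonated (aq. NH4Cl, −78 °C) to rac-2-chloro-4-(3,3-diethoxyprop-1-en-2-yl)-4-hydroxy-3-(propan-2-yloxy)cyclobut-2-en-1-one F6. This is heated in degassed toluene, the parent form of the ring expansion, to give 2-chloro-5-(diethoxymethyl)-3-(propan-2-yloxy)benzene-1,4-diol F7. One equivalent of MeI with K2CO3 under argon should alkylate the more acidic, unhindered hydroxyl beside chlorine and give 12, which the acid treatment of step 6 converts into 13.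

**Step 9 (diaryl ether).** Substitution may be slow because the nucleophile is a hindered phenoxide delocalised into its formyl group; long heating with base may degrade the aldehydes or bring displacement of the ring A chloride. The fallback uses the more electron-rich phenoxide that still carries the acetal. It sets out from 11 and 17 and comes back at 18. CsF in DMF at 80 °C releases the phenoxide of 12 from silyl ether 11 in the presence of 17 and should give 2-[3-chloro-6-(diethoxymethyl)-4-methoxy-2-(propan-2-yloxy)phenoxy]-4-methyl-6-(propan-2-yloxy)benzaldehyde F8. Dilute aqueous acid in the work-up hydrolyses the acetal to 18.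

**Step 10 (double oxidation).** Hypochlorous acid may chlorinate the alkoxy-activated rings faster than the scavenger removes it, and the doubly ortho-substituted ring B aldehyde may oxidise incompletely. The fallback replaces chlorite chemistry by an oxidant class without chlorine: 18 is oxidised with Ag2O in aqueous NaOH and ethanol, the classical method for electron-rich aromatic aldehydes, and acidification returns to 19. No new compound is made.

## Further compounds

F1 | step 3 | 3,4-bis(propan-2-yloxy)cyclobut-3-ene-1,2-dione | CC(C)OC1=C(OC(C)C)C(=O)C1=O
F2 | step 3 | rac-4-hydroxy-2,3-bis(propan-2-yloxy)cyclobut-2-en-1-one | O=C1C(OC(C)C)=C(OC(C)C)C1O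
F3 | step 3 | 3-(propan-2-yloxy)cyclobut-3-ene-1,2-dione | CC(C)OC1=CC(=O)C1=O
F4 | step 3 | lithium 1-(3,3-diethoxyprop-1-en-2-yl)-4-oxo-2-(propan-2-yloxy)cyclobut-2-en-1-olate, racemic | [Li]OC1(C(=C)C(OCC)OCC)C(OC(C)C)=CC1=O
F5 | step 3 | rac-4-[(tert-butyldimethylsilyl)oxy]-4-(3,3-diethoxyprop-1-en-2-yl)-3-(propan-2-yloxy)cyclobut-2-en-1-one | O=C1C=C(OC(C)C)C1(O[Si](C)(C)C(C)(C)C)C(=C)C(OCC)OCC
F6 | step 4 | rac-2-chloro-4-(3,3-diethoxyprop-1-en-2-yl)-4-hydroxy-3-(propan-2-yloxy)cyclobut-2-en-1-one | O=C1C(Cl)=C(OC(C)C)C1(O)C(=C)C(OCC)OCC
F7 | step 4 | 2-chloro-5-(diethoxymethyl)-3-(propan-2-yloxy)benzene-1,4-diol | Oc1cc(C(OCC)OCC)c(O)c(OC(C)C)c1Cl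
F8 | step 9 | 2-[3-chloro-6-(diethoxymethyl)-4-methoxy-2-(propan-2-yloxy)phenoxy]-4-methyl-6-(propan-2-yloxy)benzaldehyde | COc1cc(C(OCC)OCC)c(Oc2cc(C)cc(OC(C)C)c2C=O)c(OC(C)C)c1Cl
F0 | step 10 | none | none
A1 | alternative 1 | methyl 4-[2-(benzyloxy)-3-chloro-4-methoxy-6-(methoxycarbonyl)phenoxy]-6-methyl-2-oxo-2H-pyran-3-carboxylate | COC(=O)C1=C(Oc2c(C(=O)OC)cc(OC)c(Cl)c2OCc2ccccc2)C=C(C)OC1=O
A2 | alternative 1 | methyl 2-[2-(benzyloxy)-3-chloro-4-methoxy-6-(methoxycarbonyl)phenoxy]-6-methoxy-4-methylbenzoate | COC(=O)c1c(OC)cc(C)cc1Oc1c(C(=O)OC)cc(OC)c(Cl)c1OCc1ccccc1
A3 | alternative 2 | 2-(benzyloxy)-4-methyl-6-(trimethylsilyl)phenyl trifluoromethanesulfonate | Cc1cc(OCc2ccccc2)c(OS(=O)(=O)C(F)(F)F)c([Si](C)(C)C)c1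
A4 | alternative 2 | 2-(benzyloxy)-3-chloro-6-(dimethoxymethyl)-4-methoxyphenol | COc1cc(C(OC)OC)c(O)c(OCc2ccccc2)c1Cl
A5 | alternative 2 | 2-[2-(benzyloxy)-3-chloro-6-(dimethoxymethyl)-4-methoxyphenoxy]-6-(benzyloxy)-4-methylbenzoic acid | COc1cc(C(OC)OC)c(Oc2cc(C)cc(OCc3ccccc3)c2C(=O)O)c(OCc2ccccc2)c1Cl
A6 | alternative 3 | dimethyl 2-{1-[2-(benzyloxy)-3-chloro-4-methoxy-6-(methoxycarbonyl)phenoxy]-3-methylbut-2-en-1-ylidene}propanedioate | COC(=O)C(C(=O)OC)=C(Oc1c(C(=O)OC)cc(OC)c(Cl)c1OCc1ccccc1)C=C(C)C
A7 | alternative 3 | methyl 2-[2-(benzyloxy)-3-chloro-4-methoxy-6-(methoxycarbonyl)phenoxy]-6-hydroxy-4-methylbenzoate | COC(=O)c1c(O)cc(C)cc1Oc1c(C(=O)OC)cc(OC)c(Cl)c1OCc1ccccc1
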